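**Assumption:** the target has no stereocentre (it is achiral), so no enantiocontrol is needed; 5-heptylresorcinol, 1-bromo-3-fluoro-5-methoxybenzene and heptylboronic acid are taken as catalogue compounds.

## Retrosynthetic overview
- Both CO2H groups come from aryl aldehydes by one double Pinnick oxidation at the end, so no protecting group is needed.
- The heptyl group of the methoxy ring comes from an aryl bromide by B-alkyl Suzuki coupling with heptylboronic acid.
- The diaryl ether C–O bond comes from SNAr of the 4-OH of 2-heptyl-4,6-dihydroxybenzaldehyde on 2-bromo-6-fluoro-4-methoxybenzaldehyde (F reacts, Br is kept).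
- The two aldehydes come from 1-bromo-3-fluoro-5-methoxybenzene (ortho-lithiation/DMF) and 5-heptylresorcinol (Vilsmeier–Haack).
- No ring is formed: both benzene rings are bought.

## Route

Step 1
Reactants: 1 1-bromo-3-fluoro-5-methoxybenzene
Product: 4 2-bromo-6-fluoro-4-methoxybenzaldehyde, via (2-bromo-6-fluoro-4-methoxyphenyl)lithium 2 (not isolated), via lithium hemiaminolate 3 (not isolated)
Conditions: LDA (commercial solution, 1.1 equiv), THF, −78 °C, 1 h; DMF (2 equiv), −78 °C; aq HCl, 0 °C
Reagents that add atoms: N,N-dimethylformamide, CN(C)C=O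
Why: Directed ortho-metalation takes the C–H flanked by F and Br, the most acidic ring position toward LDA (as in 1-bromo-3-fluorobenzene), and DMF formylates the aryllithium at −78 °C before benzyne formation can occur.

Step 2
Reactants: 5 5-heptylbenzene-1,3-diol (5-heptylresorcinol)
Product: 7 2-heptyl-4,6-dihydroxybenzaldehyde, via aryl iminium chloride 6 (not isolated)
Conditions: POCl3 (1.5 equiv), DMF, 0 °C → rt; then H2O, 50 °C
Reagents that add atoms: N,N-dimethylformamide, CN(C)C=O; water, O
Why: Vilsmeier–Haack formylation of a 5-alkylresorcinol goes to C4 (ortho to one OH, para to the other), as known for orcinol and olivetol, and hydrolysis of the iminium salt gives the aldehyde.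

Step 3
Reactants: 7 2-heptyl-4,6-dihydroxybenzaldehyde; 4 2-bromo-6-fluoro-4-methoxybenzaldehyde (1.1 equiv)
Product: 8 2-bromo-6-(4-formyl-3-heptyl-5-hydroxyphenoxy)-4-methoxybenzaldehyde
Conditions: K2CO3 (1.5 equiv), DMF, 90 °C, N2
Reagents that add atoms: none
Why: SNAr through a Meisenheimer complex: the fluoride ortho to the formyl group is displaced by the 4-phenoxide of 7 (the more acidic OH; the 2-OH is hydrogen-bonded to CHO), while the aryl bromide is inert.

Step 4
Reactants: 8 2-bromo-6-(4-formyl-3-heptyl-5-hydroxyphenoxy)-4-methoxybenzaldehyde; 9 heptylboronic acid (2 equiv)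
Product: 10 2-(4-formyl-3-heptyl-5-hydroxyphenoxy)-6-heptyl-4-methoxybenzaldehyde
Conditions: Pd(OAc)2 (5 mol %), RuPhos (10 mol %), K3PO4 (3 equiv), toluene/H2O 10:1, 100 °C
Reagents that add atoms: none
Why: B-alkyl Suzuki–Miyaura coupling; the bulky dialkylbiarylphosphine favours reductive elimination over β-hydride elimination, and the non-enolisable aldehydes and the phenoxide tolerate the phosphate base.

Step 5
Reactants: 10 2-(4-formyl-3-heptyl-5-hydroxyphenoxy)-6-heptyl-4-methoxybenzaldehyde
Product: 11 2-(4-carboxy-3-heptyl-5-hydroxyphenoxy)-6-heptyl-4-methoxybenzoic acid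
Conditions: NaClO2 (6 equiv), NaH2PO4 (6 equiv), 2-methyl-2-butene (40 equiv), t-BuOH/THF/H2O, 0 °C → rt
Reagents that add atoms: sodium chlorite, [Na+].[O-]Cl=O
Why: Pinnick (Lindgren) oxidation converts both aryl aldehydes to acids under buffered conditions at room temperature (no decarboxylation), with 2-methyl-2-butene removing HOCl so the phenolic ring is not chlorinated.

## Compound list
1 | 1-bromo-3-fluoro-5-methoxybenzene | COc1cc(F)cc(Br)c1 | starting material
2 | (2-bromo-6-fluoro-4-methoxyphenyl)lithium | [Li]c1c(F)cc(OC)cc1Br | intermediate (not isolated)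
3 | lithium (2-bromo-6-fluoro-4-methoxyphenyl)(dimethylamino)methanolate (racemic, transient) | [Li]OC(N(C)C)c1c(F)cc(OC)cc1Br | intermediate (not isolated)
4 | 2-bromo-6-fluoro-4-methoxybenzaldehyde | COc1cc(F)c(C=O)c(Br)c1 | intermediate
5 | 5-heptylbenzene-1,3-diol | CCCCCCCc1cc(O)cc(O)c1 | starting material
6 | N-[(2-heptyl-4,6-dihydroxyphenyl)methylidene]-N-methylmethanaminium chloride | CCCCCCCc1cc(O)cc(O)c1C=[N+](C)C.[Cl-] | intermediate (not isolated)
7 | 2-heptyl-4,6-dihydroxybenzaldehyde | CCCCCCCc1cc(O)cc(O)c1C=O | intermediate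
8 | 2-bromo-6-(4-formyl-3-heptyl-5-hydroxyphenoxy)-4-methoxybenzaldehyde | CCCCCCCc1cc(Oc2cc(OC)cc(Br)c2C=O)cc(O)c1C=O | intermediate
9 | heptylboronic acid | CCCCCCCB(O)O | starting material
10 | 2-(4-formyl-3-heptyl-5-hydroxyphenoxy)-6-heptyl-4-methoxybenzaldehyde | CCCCCCCc1cc(Oc2cc(OC)cc(CCCCCCC)c2C=O)cc(O)c1C=O | intermediate
11 | 2-(4-carboxy-3-heptyl-5-hydroxyphenoxy)-6-heptyl-4-methoxybenzoic acid | CCCCCCCc1cc(Oc2cc(OC)cc(CCCCCCC)c2C(=O)O)cc(O)c1C(=O)O | target

## Summary
Total step count: 5. Longest linear sequence: 4 steps (1 → 4 → 8 → 10 → 11, or 5 → 7 → 8 → 10 → 11).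

Three steps most likely to fail:

**Step 3 (SNAr).** The phenoxide para to a formyl group is a weak nucleophile, and the fluoroarene is only moderately activated. The fallback replaces SNAr by a copper-catalysed Ullmann ether coupling and sets out from 7. The partner is made from commercial 3,5-dibromoanisole: LDA (THF, −78 °C) deprotonates between the two bromines to give (2,6-dibromo-4-methoxyphenyl)lithium F1. DMF converts this to lithium (2,6-dibromo-4-methoxyphenyl)(dimethylamino)methanolate F2, and aqueous HCl releases 2,6-dibromo-4-methoxybenzaldehyde F3. Phenol 7 is then coupled with an excess of F3 (3 equiv, the surplus recovered) using CuI, picolinic acid and K3PO4 in DMSO at 90 °C. Mono-coupling gives the bromo diaryl ether, and the fallback comes back to the route at 8.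

**Step 4 (B-alkyl Suzuki).** An sp3 boronic acid on a substrate with a free phenol and two aldehydes may give protodebromination or β-hydride elimination. The fallback sets out from 8 and uses an sp2 coupling followed by reduction. Suzuki coupling with (E)-hept-1-en-1-ylboronic acid (Pd(dppf)Cl2, K2CO3, dioxane/H2O, 80 °C) gives 2-(4-formyl-3-heptyl-5-hydroxyphenoxy)-6-[(E)-hept-1-en-1-yl]-4-methoxybenzaldehyde F4. Chemoselective hydrogenation of the C=C (H2 1 atm, Pd/C poisoned with Ph2S, EtOAc, rt) leaves the aryl aldehydes untouched and comes back to the route at 10.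

**Step 5 (double Pinnick).** The electron-rich phenolic ring may be chlorinated by HOCl despite the scavenger. The fallback sets out from 10 and deactivates the ring by acylation. Ac2O, pyridine and cat. DMAP (CH2Cl2, 0 °C) give 2-formyl-3-heptyl-5-(2-formyl-3-heptyl-5-methoxyphenoxy)phenyl acetate F5. The same chlorite oxidation then gives 2-acetoxy-4-(2-carboxy-3-heptyl-5-methoxyphenoxy)-6-heptylbenzoic acid F6. Mild hydrolysis of the aryl acetate (LiOH, THF/H2O, 0 °C, then dilute HCl) comes back to the route at 11.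

## Further compounds
F1 | step 3 | (2,6-dibromo-4-methoxyphenyl)lithium | [Li]c1c(Br)cc(OC)cc1Br
F2 | step 3 | lithium (2,6-dibromo-4-methoxyphenyl)(dimethylamino)methanolate | [Li]OC(N(C)C)c1c(Br)cc(OC)cc1Br
F3 | step 3 | 2,6-dibromo-4-methoxybenzaldehyde | COc1cc(Br)c(C=O)c(Br)c1
F4 | step 4 | 2-(4-formyl-3-heptyl-5-hydroxyphenoxy)-6-[(E)-hept-1-en-1-yl]-4-methoxybenzaldehyde | CCCCCCCc1cc(Oc2cc(OC)cc(/C=C/CCCCC)c2C=O)cc(O)c1C=O
F5 | step 5 | 2-formyl-3-heptyl-5-(2-formyl-3-heptyl-5-methoxyphenoxy)phenyl acetate | CCCCCCCc1cc(Oc2cc(OC)cc(CCCCCCC)c2C=O)cc(OC(C)=O)c1C=O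
F6 | step 5 | 2-acetoxy-4-(2-carboxy-3-heptyl-5-methoxyphenoxy)-6-heptylbenzoic acid | CCCCCCCc1cc(Oc2cc(OC)cc(CCCCCCC)c2C(=O)O)cc(OC(C)=O)c1C(=O)O
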